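The dihydropyran ring is disconnected at C4a–C4 and O1–C2 (chroman numbering), back to a phenol and 3-methylbut-2-enal. In one operation the enal is joined to an ortho carbon and the resulting vinyl ortho-quinone methide closes by oxa-6π electrocyclisation, giving the 2,2-dimethyl-2H-chromene. The step exploits the O5/C6-methyl/O7 array of the aromatic ring: with the same methoxymethyl (MOM) group on O5 and O7 the precursor, 3,5-bis(methoxymethoxy)-4-methylphenol, has a mirror plane through its hydroxyl carbon and C-methyl carbon, so the future C4a and C8 are equivalent and a single chromene results. C8 is then acylated by directed lithiation, C3 is set by salen–manganese epoxidation, and mild acid frees the phenols.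

Key step: step 3

Remark: chroman numbering (O1, C2, C3, C4, C4a, C5 to C8, C8a) is used for all bicyclic compounds; the target SMILES encodes the (3S) configuration, and that is what the route builds.

Step 1
Reactants: 1 2-methylbenzene-1,3-diol (2-methylresorcinol)
Product: 2 1,3-bis(methoxymethoxy)-2-methylbenzene
Conditions: NaH, MOMCl, DMF, 0 °C → rt
Reagents that add atoms: chloromethyl methyl ether, COCCl
Why: Williamson-type O-alkylation of the sodium bis-phenoxide with the reactive α-chloro ether should give the bis-MOM acetal cleanly, since no other nucleophilic site competes.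

Step 2
Reactants: 2 1,3-bis(methoxymethoxy)-2-methylbenzene
Product: 4 3,5-bis(methoxymethoxy)-4-methylphenol, via pinacol arylboronate 3 (not isolated)
Conditions: [Ir(OMe)(cod)]2 (1.5 mol %), 4,4'-di-tert-butyl-2,2'-bipyridine (3 mol %), B2pin2 (0.7 equiv), THF, 80 °C; then 30% aq H2O2, aq NaOH, THF, 0 °C → rt
Reagents that add atoms: bis(pinacolato)diboron, CC1(C)OB(OC1(C)C)B1OC(C)(C)C(C)(C)O1 (boronate group of intermediate 3); hydrogen peroxide, OO (phenol oxygen of 4)
Why: Sterically governed iridium-catalysed arene C–H borylation can only reach C5–H, the one ring hydrogen not ortho to a substituent, and basic peroxide then turns C–B into C–OH by 1,2-aryl migration (borylation/oxidation phenol synthesis) under conditions to which MOM acetals are inert.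

Step 3
Reactants: 4 3,5-bis(methoxymethoxy)-4-methylphenol; 5 3-methylbut-2-enal
Product: 7 5,7-bis(methoxymethoxy)-2,2,6-trimethyl-2H-chromene, via vinyl ortho-quinone methide 6 (not isolated)
Conditions: ethylenediammonium diacetate (20 mol %), xylene, 140 °C
Reagents that add atoms: none
Why: The ammonium acetate salt activates 5 as its conjugated iminium ion, which the electron-rich phenol attacks in 1,2-fashion through an ortho carbon (future C4a, forming C4a–C4), and loss of the amine from the adduct gives the (Z)-vinyl ortho-quinone methide 6. Thermal disrotatory oxa-6π electrocyclisation of 6 then forms O1–C2, closes the 2,2-dimethyl-2H-pyran ring (the only ring made here) and restores aromaticity. The closest known reaction type is the amine-salt-mediated formal [3+3] chromenylation of resorcinols and phloroglucinol ethers with enals (Knoevenagel-type condensation followed by oxa-6π electrocyclisation). No stereocenter is created, so enantiocontrol is left to step 6. Only site selectivity is needed: the mirror plane of 4 makes the two ortho carbons equivalent, the single free hydroxyl allows only one annulation, and the β,β-dimethyl substitution of 5 disfavours conjugate addition relative to attack at the carbonyl carbon.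

Step 4
Reactants: 8 3-phenylpropanoyl chloride
Product: 9 N-methoxy-N-methyl-3-phenylpropanamide
Conditions: MeNH(OMe)·HCl, K2CO3, CH2Cl2/H2O, 0 °C → rt
Reagents that add atoms: N,O-dimethylhydroxylamine hydrochloride, CNOC.Cl
Why: Schotten–Baumann N-acylation of the amine liberated by carbonate should give the Weinreb amide, the acid chloride reacting with nitrogen far faster than with water in the two-phase system.

Step 5
Reactants: 7 5,7-bis(methoxymethoxy)-2,2,6-trimethyl-2H-chromene; 9 N-methoxy-N-methyl-3-phenylpropanamide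
Product: 12 1-[5,7-bis(methoxymethoxy)-2,2,6-trimethyl-2H-chromen-8-yl]-3-phenylpropan-1-one, via 8-lithiochromene 10 (not isolated), via lithium hemiaminal adduct 11 (not isolated)
Conditions: n-BuLi, THF, 0 °C; then 9, −78 °C → rt; H2O
Reagents that add atoms: none
Why: Directed ortho-metalation should remove C8–H, the only aromatic hydrogen, which lies between the lithium-coordinating C7 OMOM group and ring oxygen O1, and the aryllithium adds to the Weinreb amide to give a chelated tetrahedral adduct that releases the ketone only on quench (Weinreb ketone synthesis), so over-addition is excluded.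

Step 6
Reactants: 12 1-[5,7-bis(methoxymethoxy)-2,2,6-trimethyl-2H-chromen-8-yl]-3-phenylpropan-1-one
Product: 13 1-[(3S,4S)-3,4-epoxy-5,7-bis(methoxymethoxy)-2,2,6-trimethyl-3,4-dihydro-2H-chromen-8-yl]-3-phenylpropan-1-one
Conditions: (S,S)-(salen)MnCl [salen = N,N'-bis(3,5-di-tert-butylsalicylidene)cyclohexane-1,2-diamine dianion, trivalent manganese] (5 mol %), 4-phenylpyridine N-oxide (20 mol %), aq NaOCl buffered to pH 11.3 with Na2HPO4, CH2Cl2, 0 °C
Reagents that add atoms: sodium hypochlorite, [Na+].[O-]Cl
Why: Jacobsen–Katsuki epoxidation, for which 2,2-dimethylchromenes are the best cis-alkene class, should transfer oxygen from the pentavalent oxo-manganese species of the (S,S)-catalyst to the alkene face that gives the (3S,4S)-epoxide, which fixes the C3 configuration of the target, while the C8 acyl group blocks the last aromatic position and tempers ring A so that the epoxide can be handled.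

Step 7
Reactants: 13 1-[(3S,4S)-3,4-epoxy-5,7-bis(methoxymethoxy)-2,2,6-trimethyl-3,4-dihydro-2H-chromen-8-yl]-3-phenylpropan-1-one
Product: 14 1-[(3S)-3-hydroxy-5,7-bis(methoxymethoxy)-2,2,6-trimethyl-3,4-dihydro-2H-chromen-8-yl]-3-phenylpropan-1-one
Conditions: H2 (1 atm), 10% Pd/C (zerovalent palladium on carbon), EtOAc, rt
Reagents that add atoms: none
Why: Palladium-catalysed hydrogenolysis of the strained benzylic C4–O bond of the aryl epoxide leaves the C3–O bond, and hence the (S) configuration, untouched, and the twisted, doubly ortho-oxygenated aryl ketone, the phenyl ring and the MOM acetals should not be reduced under one atmosphere of hydrogen.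

Step 8
Reactants: 14 1-[(3S)-3-hydroxy-5,7-bis(methoxymethoxy)-2,2,6-trimethyl-3,4-dihydro-2H-chromen-8-yl]-3-phenylpropan-1-one
Product: 15 1-[(3S)-3,5,7-trihydroxy-2,2,6-trimethyl-3,4-dihydro-2H-chromen-8-yl]-3-phenylpropan-1-one (the target)
Conditions: 3 M aq HCl/MeOH, 45 °C
Reagents that add atoms: none
Why: Acid-catalysed acetal exchange with methanol (MOM cleavage) should free both phenols, whereas the secondary alcohol, the ketone and the tertiary alkyl aryl ether (whose ionisation at C2 is disfavoured by the adjacent carbinol) tolerate dilute methanolic HCl, and C3 has no pathway to epimerise.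

Compound list
1 | 2-methylbenzene-1,3-diol | Cc1c(O)cccc1O | starting material
2 | 1,3-bis(methoxymethoxy)-2-methylbenzene | Cc1c(OCOC)cccc1OCOC | intermediate
3 | 2-[3,5-bis(methoxymethoxy)-4-methylphenyl]-4,4,5,5-tetramethyl-1,3,2-dioxaborolane | Cc1c(OCOC)cc(B2OC(C)(C)C(C)(C)O2)cc1OCOC | intermediate (not isolated)
4 | 3,5-bis(methoxymethoxy)-4-methylphenol | Cc1c(OCOC)cc(O)cc1OCOC | intermediate (precursor of the key step)
5 | 3-methylbut-2-enal | CC(C)=CC=O | starting material
6 | (6Z)-3,5-bis(methoxymethoxy)-4-methyl-6-(3-methylbut-2-en-1-ylidene)cyclohexa-2,4-dien-1-one | O=C1C=C(OCOC)C(C)=C(OCOC)/C1=C/C=C(C)C | intermediate (not isolated)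
7 | 5,7-bis(methoxymethoxy)-2,2,6-trimethyl-2H-chromene | Cc1c(OCOC)c2c(cc1OCOC)OC(C)(C)C=C2 | intermediate (product of the key step)
8 | 3-phenylpropanoyl chloride | O=C(Cl)CCc1ccccc1 | starting material
9 | N-methoxy-N-methyl-3-phenylpropanamide | CON(C)C(=O)CCc1ccccc1 | intermediate
10 | [5,7-bis(methoxymethoxy)-2,2,6-trimethyl-2H-chromen-8-yl]lithium | [Li]c1c(OCOC)c(C)c(OCOC)c2c1OC(C)(C)C=C2 | intermediate (not isolated)
11 | lithium 1-[5,7-bis(methoxymethoxy)-2,2,6-trimethyl-2H-chromen-8-yl]-1-[methoxy(methyl)amino]-3-phenylpropan-1-olate (either configuration at the new carbon) | Cc1c(OCOC)c2c(c(C(O[Li])(CCc3ccccc3)N(C)OC)c1OCOC)OC(C)(C)C=C2 | intermediate (not isolated)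
12 | 1-[5,7-bis(methoxymethoxy)-2,2,6-trimethyl-2H-chromen-8-yl]-3-phenylpropan-1-one | Cc1c(OCOC)c2c(c(C(=O)CCc3ccccc3)c1OCOC)OC(C)(C)C=C2 | intermediate
13 | 1-[(3S,4S)-3,4-epoxy-5,7-bis(methoxymethoxy)-2,2,6-trimethyl-3,4-dihydro-2H-chromen-8-yl]-3-phenylpropan-1-one | Cc1c(OCOC)c2c(c(C(=O)CCc3ccccc3)c1OCOC)OC(C)(C)[C@H]1O[C@H]12 | intermediate
14 | 1-[(3S)-3-hydroxy-5,7-bis(methoxymethoxy)-2,2,6-trimethyl-3,4-dihydro-2H-chromen-8-yl]-3-phenylpropan-1-one | Cc1c(OCOC)c2c(c(C(=O)CCc3ccccc3)c1OCOC)OC(C)(C)[C@@H](O)C2 | intermediate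
15 | 1-[(3S)-3,5,7-trihydroxy-2,2,6-trimethyl-3,4-dihydro-2H-chromen-8-yl]-3-phenylpropan-1-one | Cc1c(O)c2c(c(C(=O)CCc3ccccc3)c1O)OC(C)(C)[C@@H](O)C2 | target

Total step count: 8. Longest linear sequence: 7 (steps 1, 2, 3, 5, 6, 7, 8); step 4 is a one-step side branch.

Steps most likely to fail

Step 3. C–C bond formation at an ortho carbon flanked by OH and OMOM may be slow, so that self-condensation of the enal, or capture of the quinone methide by a second phenol, outruns ring closure. Fallback, from 4 back to 7: the phenol is O-alkylated with 3-chloro-3-methylbut-1-yne (K2CO3, KI, cat. CuI, acetone, 60 °C) to the aryl propargyl ether 1,3-bis(methoxymethoxy)-2-methyl-5-[(2-methylbut-3-yn-2-yl)oxy]benzene F1. Heating F1 in N,N-diethylaniline or xylene (140–180 °C) should trigger an aromatic propargyl Claisen rearrangement to the allenylphenol 3,5-bis(methoxymethoxy)-4-methyl-2-(3-methylbuta-1,2-dien-1-yl)phenol F2. A [1,5]-hydrogen shift then gives the same quinone methide 6, and electrocyclisation gives 7. The C–C bond is thus made intramolecularly.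

Step 7. Chemoselectivity on the metal surface may be lost through partial reduction of the aryl ketone, through isomerisation of the epoxide to the C3 ketone by hydride shift, or through stalling of the hydrogenolysis. Fallback, from 13 back to 14: LiAlH4 (THF, 0 °C) should reduce the ketone and open the epoxide at benzylic C4 in one operation to the diol 1-[(3S)-3-hydroxy-5,7-bis(methoxymethoxy)-2,2,6-trimethyl-3,4-dihydro-2H-chromen-8-yl]-3-phenylpropan-1-ol F7 (both carbinol epimers, inconsequential). MnO2 (CH2Cl2, rt) then re-oxidises only the benzylic carbinol and returns 14.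

Step 6. Facial selectivity of oxygen transfer may be insufficient on a chromene that carries a peri OMOM group and the C8 acyl group, and hypochlorite may chlorinate alpha to the ketone. Fallback, from 7 back to 14, by reordering so that the unacylated chromene is epoxidised:
- Epoxidation of 7 with (S,S)-(salen)MnCl, mCPBA and N-methylmorpholine N-oxide (CH2Cl2, −78 °C) should give the acid-labile epoxide (3S,4S)-3,4-epoxy-5,7-bis(methoxymethoxy)-2,2,6-trimethyl-3,4-dihydro-2H-chromene F3, which is used crude.
- LiAlH4 (THF, 0 °C) opens F3 at benzylic C4 to the chromanol (3S)-5,7-bis(methoxymethoxy)-2,2,6-trimethyl-3,4-dihydro-2H-chromen-3-ol F4.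
- n-BuLi (2.3 equiv, THF, 0 °C) converts F4 into the C8-lithiated lithium alkoxide lithium (3S)-8-lithio-5,7-bis(methoxymethoxy)-2,2,6-trimethyl-3,4-dihydro-2H-chromen-3-olate F5.
- F5 adds to 9 (−78 °C → rt) to give the tetrahedral adduct dilithium (3S)-8-{1-[methoxy(methyl)amino]-1-oxido-3-phenylpropyl}-5,7-bis(methoxymethoxy)-2,2,6-trimethyl-3,4-dihydro-2H-chromen-3-olate F6, and aqueous quench gives 14.

Further compounds
F1 | step 3 | 1,3-bis(methoxymethoxy)-2-methyl-5-[(2-methylbut-3-yn-2-yl)oxy]benzene | Cc1c(OCOC)cc(OC(C)(C)C#C)cc1OCOC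
F2 | step 3 | 3,5-bis(methoxymethoxy)-4-methyl-2-(3-methylbuta-1,2-dien-1-yl)phenol | Cc1c(OCOC)cc(O)c(C=C=C(C)C)c1OCOC
F3 | step 6 | (3S,4S)-3,4-epoxy-5,7-bis(methoxymethoxy)-2,2,6-trimethyl-3,4-dihydro-2H-chromene | Cc1c(OCOC)c2c(cc1OCOC)OC(C)(C)[C@H]1O[C@H]12
F4 | step 6 | (3S)-5,7-bis(methoxymethoxy)-2,2,6-trimethyl-3,4-dihydro-2H-chromen-3-ol | Cc1c(OCOC)c2c(cc1OCOC)OC(C)(C)[C@@H](O)C2
F5 | step 6 | lithium (3S)-8-lithio-5,7-bis(methoxymethoxy)-2,2,6-trimethyl-3,4-dihydro-2H-chromen-3-olate | Cc1c(OCOC)c2c(c([Li])c1OCOC)OC(C)(C)[C@@H](O[Li])C2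
F6 | step 6 | dilithium (3S)-8-{1-[methoxy(methyl)amino]-1-oxido-3-phenylpropyl}-5,7-bis(methoxymethoxy)-2,2,6-trimethyl-3,4-dihydro-2H-chromen-3-olate | Cc1c(OCOC)c2c(c(C(O[Li])(CCc3ccccc3)N(C)OC)c1OCOC)OC(C)(C)[C@@H](O[Li])C2
F7 | step 7 | 1-[(3S)-3-hydroxy-5,7-bis(methoxymethoxy)-2,2,6-trimethyl-3,4-dihydro-2H-chromen-8-yl]-3-phenylpropan-1-ol | Cc1c(OCOC)c2c(c(C(O)CCc3ccccc3)c1OCOC)OC(C)(C)[C@@H](O)C2
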